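The readings stem from a simulated flask for substances that don't exist.

Your vessel is closed and stirred, and the flask in it differs from the zeta run in one charge: it holds twice the scavenger.

in all of them: free catalyst 0.2 mol%; added ligand 2.1 mM
- epsilon: substrate 0.49 M; partner 1.1 equiv; scavenger 0.80 equiv; run made earlier
- eta: substrate 1.1 M; partner 1.1 equiv; scavenger 0.80 equiv; run made earlier
- zeta: substrate 0.73 M; partner 1.1 equiv; scavenger 0.40 equiv; run made earlier
- flask: substrate 0.73 M; partner 1.10 equiv; scavenger 0.800 equiv; time 3.0 h

| run | time / h | substrate / % | target / % |
|---|---|---|---|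
| epsilon | 0.250 | 94.3 | 5.3 |
| epsilon | 0.667 | 86.2 | 13.4 |
| epsilon | 1.50 | 72.3 | 27.1 |
| epsilon | 4.00 | 41.5 | 57.9 |
| eta | 0.833 | 73.3 | 26.9 |
| eta | 2.00 | 45.6 | 54.4 |
| eta | 2.50 | 36.2 | 63.3 |
| eta | 4.00 | 17.2 | 82.6 |
| zeta | 0.250 | 92.4 | 6.5 |
| zeta | 0.667 | 82.8 | 16.8 |
| zeta | 1.50 | 64.6 | 34.7 |
| zeta | 4.00 | 32.1 | 68.1 |

(scatter of a reading: 0.3 percentage points)

1. part of the substrate that has reacted at 3.0 h
2. share of the unused partner that is free and not bound as idle adduct, at 3.0 h

- for released group the idle adduct is counted in
- steps under discussion: partner + free catalyst -> catalyst intermediate A; substrate + catalyst intermediate A <-> catalyst intermediate B; catalyst intermediate B <-> released group + catalyst intermediate C; catalyst intermediate C -> catalyst intermediate D; catalyst intermediate D -> free catalyst + target; partner + released group <-> idle adduct; scavenger + released group -> scavenged by-product; free catalyst + added ligand <-> idle complex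
- the earlier runs do not show how much of partner is bound; that part of a forecast is a guess

Each substrate that reacts releases one released group, and each scavenger takes one. So read the zeta run as a race. At 1.50 h it had reacted 35.4% of its substrate, less than its 0.40 equiv of scavenger. At 4.00 h it had reacted 67.9%, more than that charge.

Here is my own reckoning. Treat substrate loss as pseudo-first-order. The last zeta reading gives 0.284 h⁻¹, and so an estimate of 57.4% reacted at 3.0 h. That first answer lies below the flask's 0.800 equiv of scavenger, so the flask should stay in the covered stretch, where substrate reacted is below scavenger charged. Go round again with the earlier zeta reading, taken inside that stretch. It reads 0.291 h⁻¹, slightly faster, and gives 58.3%.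

Scavenger charged less substrate reacted, per substrate charged, is then 0.217 equiv for the flask: this is the scavenger margin. The zeta run at its last reading stood short by 0.279 equiv.

The forecast, slightly above my figure, gives 58.5% reacted and 80% free, judging that “bound partner should be modest if scavenging keeps pace”.

The flask gives 59.1% reacted and 88.4% of the unused partner free, with 36% of its scavenger left. With the flask's own conversion the margin is 0.209 equiv, while the scavenger left is 0.284 equiv, which is more. That gap is released group not yet scavenged, standing as released group at 0.0119 M and as idle adduct at 0.0429 M.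

    partner + free catalyst → catalyst intermediate A (k = 0.280 M⁻¹ s⁻¹)
    substrate + catalyst intermediate A ⇌ catalyst intermediate B (K = 1.00 M⁻¹, k = 0.140 M⁻¹ s⁻¹)
    catalyst intermediate B ⇌ released group + catalyst intermediate C (K = 0.850 M, k = 1.60 s⁻¹)
    catalyst intermediate C → catalyst intermediate D (k = 0.250 s⁻¹)
    catalyst intermediate D → free catalyst + target (k = 0.200 s⁻¹)
    partner + released group ⇌ idle adduct, settled at all times (K = 11.0 M⁻¹)
    scavenger + released group → scavenged by-product (k = 0.0110 M⁻¹ s⁻¹)
    free catalyst + added ligand ⇌ idle complex (K = 430 M⁻¹, k = 0.100 M⁻¹ s⁻¹)

Now take the neighbour flask with 0.200 equiv of scavenger. Its margin, from my 58.3%, is a shortfall of 0.383 equiv, so more of its partner should be bound there. Computed, that flask has 1.9% of its scavenger left, 56.2% reacted and 52.7% of its unused partner free.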